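**Plan**
- Retrosynthesis: first the aryl ether bond O1'–C2' of ring C' of the 6-methylflavan unit is cut (Mitsunobu closure). Then ring A' of that unit is cut at C7'–C8' and C4a'–C8a' (benzannulation). This leaves a siloxyalkyne that carries the finished (2S)-flavan of unit 1 and a 3-methoxy-4-methylcyclobutenone that carries the C4'–C2' chain.
- Enabling feature: ring A' (C4a'-alkyl, C5'-OMe, C6'-Me, C7'-OH, C8'-CH2Ar, C8a'-O) is a hexasubstituted benzene with oxygen on alternate carbons, which is the pattern a vinylketene plus ynol ether benzannulation delivers; its C8' substituent is the methylene bridge.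
- Forward: rings A, B and C of unit 1 come preformed from alpinetin, which is extended at C8 to the siloxyalkyne. The chain fragment is joined to methoxyacetylene and methylketene to give the cyclobutenone. The two fragments are united as ring A' forms, and ring C' is closed last.
- Stereochemistry: C2 is carried unchanged from (2S)-alpinetin; C2' comes from (R)-3-chloro-1-phenylpropan-1-ol by inversion in the final ring closure.

Key step: step 11

Assumption: the C4 epimers of 3 and of 18, the quaternary centre of 20, the C6 centre of 22 and the alkene isomers of 19–21 are carried as mixtures, because these centres and double bonds all end as aromatic or methylene carbons. Flavan (2-phenylchroman) numbering is used, primed for the 6-methyl unit.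

**Step 1**
Reactants: 1 (2S)-alpinetin [(2S)-7-hydroxy-5-methoxyflavanone]
Product: 2 (2S)-5-methoxy-7-(triisopropylsilyloxy)flavanone
Conditions: TIPSCl, imidazole, DMF, rt
Reagents that add atoms: triisopropylsilyl chloride, CC(C)[Si](Cl)(C(C)C)C(C)C
Why: Imidazole-promoted silyl ether formation at the only hydroxyl, the acidic C7 phenol, is a standard protection, and the weak base should not open the flavanone to the chalcone, so C2 stays (S).

**Step 2**
Reactants: 2 (2S)-5-methoxy-7-(triisopropylsilyloxy)flavanone
Product: 3 (2S,4S)-5-methoxy-7-(triisopropylsilyloxy)flavan-4-ol (2,4-cis, major epimer expected)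
Conditions: NaBH4, THF/MeOH, 0 °C
Reagents that add atoms: none
Why: Borohydride reduction of the aryl ketone should deliver hydride axially to give mainly the 2,4-cis alcohol with equatorial phenyl and hydroxyl, and the C4 configuration is of no consequence because this centre is removed in step 3.

**Step 3**
Reactants: 3 (2S,4S)-5-methoxy-7-(triisopropylsilyloxy)flavan-4-ol
Product: 4 (2S)-5-methoxy-7-(triisopropylsilyloxy)flavan
Conditions: Et3SiH (5 equiv), TFA, CH2Cl2, −20 → 0 °C
Reagents that add atoms: none
Why: Ionic hydrogenation (Kursanov–Parnes deoxygenation) should work because the C4 cation is stabilised by the 5-OMe, 7-OSi and O1 donors and is trapped by excess silane before it can alkylate another arene, whereas ionisation at C2 lacks such stabilisation and the (S) centre is kept.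

**Step 4**
Reactants: 4 (2S)-5-methoxy-7-(triisopropylsilyloxy)flavan
Product: 5 (2S)-8-bromo-5-methoxy-7-(triisopropylsilyloxy)flavan
Conditions: NBS, CH2Cl2, −78 → 0 °C
Reagents that add atoms: N-bromosuccinimide, O=C1CCC(=O)N1Br
Why: Electrophilic aromatic bromination of the phloroglucinol-type ring is fast at low temperature, and C8 (para to the 5-OMe group, flanked by the tied-back ring oxygen) is less hindered than C6 between OMe and OTIPS, in line with the known C8 preference of NBS on 5,7-dialkoxyflavans.

**Step 5**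
Reactants: 5 (2S)-8-bromo-5-methoxy-7-(triisopropylsilyloxy)flavan
Product: 6 ethyl 2-[(2S)-5-methoxy-7-(triisopropylsilyloxy)flavan-8-yl]acetate
Conditions: BrZnCH2CO2Et (commercial Et2O solution), Pd(dba)2 (5 mol %), XPhos (10 mol %), THF, 60 °C
Reagents that add atoms: (2-ethoxy-2-oxoethyl)zinc bromide, CCOC(=O)C[Zn]Br
Why: Palladium-catalysed α-arylation of a zinc ester enolate (Reformatsky-type Negishi coupling) runs under near-neutral conditions that spare the silyl ether, and the bulky biaryl phosphine is chosen to drive oxidative addition at the electron-rich, doubly ortho-substituted bromide.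

**Step 6**
Reactants: 6 ethyl 2-[(2S)-5-methoxy-7-(triisopropylsilyloxy)flavan-8-yl]acetate
Product: 9 (2S)-5-methoxy-7-(triisopropylsilyloxy)-8-[3-(triisopropylsilyloxy)prop-2-yn-1-yl]flavan, via lithium dibromoenolate 7 (not isolated), via lithium ynolate 8 (not isolated)
Conditions: CH2Br2, lithium 2,2,6,6-tetramethylpiperidide (LiTMP), THF, −78 °C; LiN(SiMe3)2; n-BuLi, −78 °C → rt; TIPSCl, −78 °C → rt
Reagents that add atoms: dibromomethane, BrCBr; triisopropylsilyl chloride, CC(C)[Si](Cl)(C(C)C)C(C)C
Why: Kowalski ynolate synthesis, in which LiCHBr2 adds to the ester, the dibromoketone is enolised, bromine–lithium exchange triggers the 1,2-shift to the ynolate and the bulky silyl chloride reacts at oxygen to give the siloxyalkyne.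

**Step 7**
Reactants: 10 (R)-3-chloro-1-phenylpropan-1-ol
Product: 11 (R)-tert-butyl(3-chloro-1-phenylpropoxy)dimethylsilane
Conditions: TBSCl, imidazole, DMF, rt
Reagents that add atoms: tert-butyldimethylsilyl chloride, CC(C)(C)[Si](C)(C)Cl
Why: Standard silyl ether protection of the secondary alcohol breaks no bond at the stereocentre, so the (R) configuration is retained.

**Step 8**
Reactants: 11 (R)-tert-butyl(3-chloro-1-phenylpropoxy)dimethylsilane
Product: 12 (R)-tert-butyl(3-iodo-1-phenylpropoxy)dimethylsilane
Conditions: NaI, acetone, reflux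
Reagents that add atoms: sodium iodide, [Na+].[I-]
Why: Finkelstein halide exchange at the primary carbon is driven by precipitation of NaCl and gives the better alkylating agent without touching the remote stereocentre.

**Step 9**
Reactants: 13 chloroacetaldehyde dimethyl acetal; 12 (R)-tert-butyl(3-iodo-1-phenylpropoxy)dimethylsilane
Product: 15 (R)-tert-butyl[(5-methoxy-1-phenylpent-4-yn-1-yl)oxy]dimethylsilane, via sodium methoxyacetylide 14 (not isolated)
Conditions: NaNH2 (3 equiv), liquid NH3, −33 °C; then 12 in THF, −33 °C → rt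
Reagents that add atoms: none
Why: Double elimination of the chloroacetal with sodium amide gives the alkoxyacetylide, which is alkylated by the primary iodide in an SN2 reaction, the classical 1-alkoxy-1-alkyne synthesis, and the methyl ynol ether has no retro-ene pathway on later heating.

**Step 10**
Reactants: 15 (R)-tert-butyl[(5-methoxy-1-phenylpent-4-yn-1-yl)oxy]dimethylsilane; 16 propionyl chloride
Product: 18 2-[(3R)-3-(tert-butyldimethylsilyloxy)-3-phenylpropyl]-3-methoxy-4-methylcyclobut-2-en-1-one (both C4 epimers), via methylketene 17 (not isolated)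
Conditions: Et3N, CH2Cl2, slow addition of 16, rt → 40 °C
Reagents that add atoms: none
Why: Ketene–ynol ether [2+2] cycloaddition, in which methylketene formed by dehydrochlorination bonds through its carbonyl carbon to the nucleophilic chain-bearing alkyne carbon, so the chain ends at C2, OMe at C3 and Me at C4, with C4 formed as an inconsequential mixture.

**Step 11**
Reactants: 18 2-[(3R)-3-(tert-butyldimethylsilyloxy)-3-phenylpropyl]-3-methoxy-4-methylcyclobut-2-en-1-one; 9 (2S)-5-methoxy-7-(triisopropylsilyloxy)-8-[3-(triisopropylsilyloxy)prop-2-yn-1-yl]flavan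
Product: 23 (2S)-8-{[3-[(3R)-3-(tert-butyldimethylsilyloxy)-3-phenylpropyl]-6-hydroxy-4-methoxy-5-methyl-2-(triisopropylsilyloxy)phenyl]methyl}-5-methoxy-7-(triisopropylsilyloxy)flavan, via vinylketene 19 (not isolated), via vinylcyclobutenone 20 (not isolated), via dienylketene 21 (not isolated), via cyclohexadienone 22 (not isolated)
Conditions: 18 (1.2 equiv), PhMe, degassed, sealed tube, 110 °C then 150 °C
Reagents that add atoms: none
Why: Thermal conrotatory 4π opening of cyclobutenone 18 (methyl turning outward) gives vinylketene 19, whose carbonyl carbon is attacked by the CH2Ar-bearing carbon of siloxyalkyne 9 in a [2+2] cycloaddition that forms C7'–C8' and C4a'–C8a' and gives vinylcyclobutenone 20. A second 4π opening gives dienylketene 21, and ring A' then closes by a thermally allowed disrotatory 6π electrocyclisation that re-forms the C6'–C7' bond, after which cyclohexadienone 22 tautomerises to phenol 23. The closest known reaction type is the Danheiser benzannulation of cyclobutenones with trialkylsiloxyalkynes to resorcinol monosilyl ethers, here with the less common 3-alkoxy substitution on the cyclobutenone. No stereocentre is created, since the C4 centre of 18 and the transient centres of 20 and 22 end as aromatic carbons, and the two existing centres are remote from the reacting atoms and are carried through unchanged. The step needs regiocontrol in the ketene–alkyne union and cross-pairing of the two flavan halves: the first is secured by the oxygen-induced polarisation of the ynol ether, which places CH2Ar beside the new C7' hydroxyl and the siloxy group beside the chain, and the second by the bridging methylene already sitting on the alkyne. The ground-state stabilisation of the 3-methoxycyclobutenone is met by staged heating in a closed vessel with the cheaper cyclobutenone in slight excess, which the thermally robust silyl ynol ether should tolerate.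

**Step 12**
Reactants: 23 benzannulation phenol (name as in step 11)
Product: 24 (2S)-8-{[2,6-dihydroxy-3-[(3R)-3-hydroxy-3-phenylpropyl]-4-methoxy-5-methylphenyl]methyl}-5-methoxyflavan-7-ol
Conditions: n-Bu4NF, AcOH, THF, argon, 0 °C → rt
Reagents that add atoms: none
Why: Fluoride-mediated desilylation should cleave both aryl TIPS ethers and the benzylic TBS ether in one operation, with acetic acid buffering the electron-rich phenoxides against oxidation and no bond at a stereocentre being broken.

**Step 13**
Reactants: 24 (2S)-8-{[2,6-dihydroxy-3-[(3R)-3-hydroxy-3-phenylpropyl]-4-methoxy-5-methylphenyl]methyl}-5-methoxyflavan-7-ol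
Product: 25 (2S)-8-{[(2S)-7-hydroxy-5-methoxy-6-methyl-2-phenylchroman-8-yl]methyl}-5-methoxy-2-phenylchroman-7-ol (target)
Conditions: PPh3, DIAD, THF (high dilution), 0 °C → rt
Reagents that add atoms: none
Why: Intramolecular Mitsunobu etherification, in which the carbinol is activated as its alkoxyphosphonium ion and displaced by the C8a' phenol, the only hydroxyl able to reach it (6-exo-tet), with SN2 inversion that converts the (R)-carbinol into the (2'S) centre of ring C'.

**Compound list**
1 | (2S)-alpinetin, (2S)-7-hydroxy-5-methoxyflavanone | COc1cc(O)cc2c1C(=O)C[C@@H](c1ccccc1)O2 | starting material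
2 | (2S)-5-methoxy-7-(triisopropylsilyloxy)flavanone | COc1cc(O[Si](C(C)C)(C(C)C)C(C)C)cc2c1C(=O)C[C@@H](c1ccccc1)O2 | intermediate
3 | (2S,4S)-5-methoxy-7-(triisopropylsilyloxy)flavan-4-ol (2,4-cis) | COc1cc(O[Si](C(C)C)(C(C)C)C(C)C)cc2c1[C@@H](O)C[C@@H](c1ccccc1)O2 | intermediate
4 | (2S)-5-methoxy-7-(triisopropylsilyloxy)flavan | COc1cc(O[Si](C(C)C)(C(C)C)C(C)C)cc2c1CC[C@@H](c1ccccc1)O2 | intermediate
5 | (2S)-8-bromo-5-methoxy-7-(triisopropylsilyloxy)flavan | COc1cc(O[Si](C(C)C)(C(C)C)C(C)C)c(Br)c2c1CC[C@@H](c1ccccc1)O2 | intermediate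
6 | ethyl 2-[(2S)-5-methoxy-7-(triisopropylsilyloxy)flavan-8-yl]acetate | CCOC(=O)Cc1c(O[Si](C(C)C)(C(C)C)C(C)C)cc(OC)c2c1O[C@H](c1ccccc1)CC2 | intermediate
7 | lithium enolate of the 1,1-dibromo-3-arylpropan-2-one from 6 | [Li]OC(Cc1c(O[Si](C(C)C)(C(C)C)C(C)C)cc(OC)c2c1O[C@H](c1ccccc1)CC2)=C(Br)Br | intermediate (not isolated)
8 | lithium 3-[(2S)-5-methoxy-7-(triisopropylsilyloxy)flavan-8-yl]prop-1-yn-1-olate | [Li]OC#CCc1c(O[Si](C(C)C)(C(C)C)C(C)C)cc(OC)c2c1O[C@H](c1ccccc1)CC2 | intermediate (not isolated)
9 | (2S)-5-methoxy-7-(triisopropylsilyloxy)-8-[3-(triisopropylsilyloxy)prop-2-yn-1-yl]flavan | CC(C)[Si](C(C)C)(C(C)C)OC#CCc1c(O[Si](C(C)C)(C(C)C)C(C)C)cc(OC)c2c1O[C@H](c1ccccc1)CC2 | intermediate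
10 | (R)-3-chloro-1-phenylpropan-1-ol | O[C@H](CCCl)c1ccccc1 | starting material
11 | (R)-tert-butyl(3-chloro-1-phenylpropoxy)dimethylsilane | CC(C)(C)[Si](C)(C)O[C@H](CCCl)c1ccccc1 | intermediate
12 | (R)-tert-butyl(3-iodo-1-phenylpropoxy)dimethylsilane | CC(C)(C)[Si](C)(C)O[C@H](CCI)c1ccccc1 | intermediate
13 | chloroacetaldehyde dimethyl acetal | COC(CCl)OC | starting material
14 | sodium methoxyacetylide | [Na]C#COC | intermediate (not isolated)
15 | (R)-tert-butyl[(5-methoxy-1-phenylpent-4-yn-1-yl)oxy]dimethylsilane | COC#CCC[C@@H](O[Si](C)(C)C(C)(C)C)c1ccccc1 | intermediate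
16 | propionyl chloride | CCC(Cl)=O | starting material
17 | methylketene | CC=C=O | intermediate (not isolated)
18 | 2-[(3R)-3-(tert-butyldimethylsilyloxy)-3-phenylpropyl]-3-methoxy-4-methylcyclobut-2-en-1-one (C4 epimers) | CC1C(=O)C(CC[C@@H](O[Si](C)(C)C(C)(C)C)c2ccccc2)=C1OC | intermediate
19 | 2-[(3R)-3-(tert-butyldimethylsilyloxy)-3-phenylpropyl]-3-methoxypenta-1,3-dien-1-one (vinylketene) | CC=C(OC)C(CC[C@@H](O[Si](C)(C)C(C)(C)C)c1ccccc1)=C=O | intermediate (not isolated)
20 | 2-(flavan-8-ylmethyl)-3-(triisopropylsilyloxy)-4-(1-methoxyprop-1-enyl)-4-[(3R)-3-(tert-butyldimethylsilyloxy)-3-phenylpropyl]cyclobut-2-en-1-one, the [2+2] adduct | CC=C(OC)C1(CC[C@@H](O[Si](C)(C)C(C)(C)C)c2ccccc2)C(=O)C(Cc2c(O[Si](C(C)C)(C(C)C)C(C)C)cc(OC)c3c2O[C@H](c2ccccc2)CC3)=C1O[Si](C(C)C)(C(C)C)C(C)C | intermediate (not isolated)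
21 | dienylketene from ring opening of 20 | CC=C(OC)C(CC[C@@H](O[Si](C)(C)C(C)(C)C)c1ccccc1)=C(O[Si](C(C)C)(C(C)C)C(C)C)C(Cc1c(O[Si](C(C)C)(C(C)C)C(C)C)cc(OC)c2c1O[C@H](c1ccccc1)CC2)=C=O | intermediate (not isolated)
22 | 6-methylcyclohexa-2,4-dien-1-one tautomer of 23 | CC1C(=O)C(Cc2c(O[Si](C(C)C)(C(C)C)C(C)C)cc(OC)c3c2O[C@H](c2ccccc2)CC3)=C(O[Si](C(C)C)(C(C)C)C(C)C)C(CC[C@@H](O[Si](C)(C)C(C)(C)C)c2ccccc2)=C1OC | intermediate (not isolated)
23 | (2S)-8-{[3-[(3R)-3-(tert-butyldimethylsilyloxy)-3-phenylpropyl]-6-hydroxy-4-methoxy-5-methyl-2-(triisopropylsilyloxy)phenyl]methyl}-5-methoxy-7-(triisopropylsilyloxy)flavan | CC(C)(C)[Si](C)(C)O[C@H](CCc1c(OC)c(C)c(O)c(Cc2c(O[Si](C(C)C)(C(C)C)C(C)C)cc(OC)c3c2O[C@H](c2ccccc2)CC3)c1O[Si](C(C)C)(C(C)C)C(C)C)c1ccccc1 | intermediate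
24 | (2S)-8-{[2,6-dihydroxy-3-[(3R)-3-hydroxy-3-phenylpropyl]-4-methoxy-5-methylphenyl]methyl}-5-methoxyflavan-7-ol | O[C@H](CCc1c(OC)c(C)c(O)c(Cc2c(O)cc(OC)c3c2O[C@H](c2ccccc2)CC3)c1O)c1ccccc1 | intermediate
25 | (2S)-8-{[(2S)-7-hydroxy-5-methoxy-6-methyl-2-phenylchroman-8-yl]methyl}-5-methoxy-2-phenylchroman-7-ol | COc1cc(O)c(Cc2c(O)c(C)c(OC)c3c2O[C@H](c2ccccc2)CC3)c2c1CC[C@@H](c1ccccc1)O2 | target

**Totals**
Total step count: 13. Longest linear sequence: 9 steps (steps 1–6, then 11–13); the cyclobutenone branch is steps 7–10.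

**Steps most likely to fail**

Step 11. The vinylogous-ester stabilisation of the 3-methoxycyclobutenone may make the first ring opening so slow that, at the temperature needed, vinylketene dimerisation, capture of the ketene by the product phenol or degradation of the ynol silyl ether outrun the [2+2] union. The fallback makes the same vinylketene without any electrocyclic opening, by 1,4-dehydrochlorination of an unsaturated acid chloride. It sets out from iodide 12, which should alkylate the sodium enolate of ethyl 3-oxopentanoate (NaH, THF/DMF) to give ethyl 2-[(3R)-3-(tert-butyldimethylsilyloxy)-3-phenylpropyl]-3-oxopentanoate F1. O-Methylation of its potassium enolate (KN(SiMe3)2, MeOTf, THF/DMPU) should give ethyl 2-[(3R)-3-(tert-butyldimethylsilyloxy)-3-phenylpropyl]-3-methoxypent-2-enoate F2. Saponification (LiOH, aqueous THF/MeOH) should give the corresponding 3-methoxypent-2-enoic acid F3, and neutral chlorination with 1-chloro-N,N,2-trimethylpropenylamine should give the 3-methoxypent-2-enoyl chloride F4. Treating F4 with Et3N in toluene in the presence of siloxyalkyne 9 should remove a γ-hydrogen to give vinylketene 19 at or near room temperature; gentle heating then carries it through 20, 21 and 22. The fallback comes back to the route at phenol 23.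

Step 6. The arylacetate has acidic benzylic α-hydrogens, so enolisation by LiCHBr2 or LiTMP may compete with carbonyl addition and return the ester on work-up, and the rearrangement to the ynolate may be incomplete. The fallback reaches the ynolate by oxidation of a lithium acetylide instead. It sets out from ester 6, which is reduced with i-Bu2AlH at −78 °C to 2-[(2S)-5-methoxy-7-(triisopropylsilyloxy)flavan-8-yl]acetaldehyde F5. Corey–Fuchs olefination (CBr4, PPh3) should give (2S)-8-(3,3-dibromoprop-2-en-1-yl)-5-methoxy-7-(triisopropylsilyloxy)flavan F6, and n-BuLi (2 equiv, −78 °C) followed by an aqueous quench should give (2S)-5-methoxy-8-(prop-2-yn-1-yl)-7-(triisopropylsilyloxy)flavan F7. Deprotonation of F7 with n-BuLi and oxidation of the acetylide with t-BuOOLi (from t-BuOOH and LiN(SiMe3)2, −78 → 0 °C) should give ynolate 8. Silylation with TIPSOTf brings the fallback back to the route at siloxyalkyne 9.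

Step 5. Oxidative addition at the electron-rich C8–Br bond, flanked by OTIPS and the ring oxygen, may be sluggish, so that protodebromination and self-condensation of the zinc enolate take over. The fallback uses bromine–lithium exchange and an ionic deoxygenation instead of cross-coupling. It sets out from bromide 5, which is treated with n-BuLi in THF at −78 °C (kept cold to suppress O-to-C silyl migration) and added to excess diethyl oxalate to give ethyl 2-[(2S)-5-methoxy-7-(triisopropylsilyloxy)flavan-8-yl]-2-oxoacetate F8. NaBH4 reduction should give ethyl 2-hydroxy-2-[(2S)-5-methoxy-7-(triisopropylsilyloxy)flavan-8-yl]acetate F9 as a mixture of epimers. Et3SiH/TFA should then remove the benzylic hydroxyl through the donor-stabilised cation, and the fallback comes back to the route at ester 6.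

**Further compounds**
F1 | step 11 | ethyl 2-[(3R)-3-(tert-butyldimethylsilyloxy)-3-phenylpropyl]-3-oxopentanoate | CCC(=O)C(CC[C@@H](O[Si](C)(C)C(C)(C)C)c1ccccc1)C(=O)OCC
F2 | step 11 | ethyl 2-[(3R)-3-(tert-butyldimethylsilyloxy)-3-phenylpropyl]-3-methoxypent-2-enoate | CCOC(=O)C(CC[C@@H](O[Si](C)(C)C(C)(C)C)c1ccccc1)=C(CC)OC
F3 | step 11 | 2-[(3R)-3-(tert-butyldimethylsilyloxy)-3-phenylpropyl]-3-methoxypent-2-enoic acid | CCC(OC)=C(CC[C@@H](O[Si](C)(C)C(C)(C)C)c1ccccc1)C(=O)O
F4 | step 11 | 2-[(3R)-3-(tert-butyldimethylsilyloxy)-3-phenylpropyl]-3-methoxypent-2-enoyl chloride | CCC(OC)=C(CC[C@@H](O[Si](C)(C)C(C)(C)C)c1ccccc1)C(Cl)=O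
F5 | step 6 | 2-[(2S)-5-methoxy-7-(triisopropylsilyloxy)flavan-8-yl]acetaldehyde | O=CCc1c(O[Si](C(C)C)(C(C)C)C(C)C)cc(OC)c2c1O[C@H](c1ccccc1)CC2
F6 | step 6 | (2S)-8-(3,3-dibromoprop-2-en-1-yl)-5-methoxy-7-(triisopropylsilyloxy)flavan | BrC(Br)=CCc1c(O[Si](C(C)C)(C(C)C)C(C)C)cc(OC)c2c1O[C@H](c1ccccc1)CC2
F7 | step 6 | (2S)-5-methoxy-8-(prop-2-yn-1-yl)-7-(triisopropylsilyloxy)flavan | C#CCc1c(O[Si](C(C)C)(C(C)C)C(C)C)cc(OC)c2c1O[C@H](c1ccccc1)CC2
F8 | step 5 | ethyl 2-[(2S)-5-methoxy-7-(triisopropylsilyloxy)flavan-8-yl]-2-oxoacetate | CCOC(=O)C(=O)c1c(O[Si](C(C)C)(C(C)C)C(C)C)cc(OC)c2c1O[C@H](c1ccccc1)CC2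
F9 | step 5 | ethyl 2-hydroxy-2-[(2S)-5-methoxy-7-(triisopropylsilyloxy)flavan-8-yl]acetate | CCOC(=O)C(O)c1c(O[Si](C(C)C)(C(C)C)C(C)C)cc(OC)c2c1O[C@H](c1ccccc1)CC2
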